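## Retrosynthetic overview

1. Ten-membered carbocycle last: C4=C5 (Z) by ring-closing metathesis of an open-chain styryl/isopropenyl diene.
2. C2–C3 by a reagent-controlled boron aldol with methacrolein; C8–O isovalerate bond by an invertive Mitsunobu esterification.
3. C7–C8 by zinc Barbier union of a (5R)-3-(bromomethyl)-5-styrylbutenolide with (3R)-3-hydroxy-3-methyl-4-oxopentanal.
4. Lactone ring first: C6–O ester bond between a lipase-resolved bis-allylic alcohol and 2-(bromomethyl)acrylic acid, then butenolide ring-closing metathesis.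
5. Key step: the keto-aldehyde comes from achiral 3-methylpenta-1,4-dien-3-ol by two C–O bond-forming Wacker oxidations, the first a new enantioselective desymmetrisation that sets C10 and the C1 ketone.

Numbering: C1–C15 in the text are germacrane locants (C1 ketone, C3 carbinol, C4=C5 alkene with C15 methyl, C6 lactone O–CH, C7 ring-fusion CH, C8 ester carbinol, C10 tertiary carbinol with C14 methyl, C11=C13 methylidene, C12 lactone carbonyl). The target is 3R,6R,7R,8R,10R,4Z with a trans-fused lactone.

Assumption: the zinc Barbier step is taken to give the 7,8-anti (8S) carbinol expected from a ring-locked E-type allylzinc in a closed transition state (hence the invertive esterification), and the enantiomers of the step 1 ligand and of Ipc2BCl are chosen to give C10 R and C3 R, to be confirmed on the first run.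

## Route

Step 1
Reactants: 1 3-methylpenta-1,4-dien-3-ol
Product: 2 (3R)-3-hydroxy-3-methylpent-4-en-2-one
Conditions: Pd(MeCN)2Cl2 (5 mol %), 4-tert-butyl-2-(quinolin-2-yl)-4,5-dihydrooxazole (6 mol %, enantiomer giving 2), AgSbF6 (12 mol %), aq. TBHP (1.3 equiv), CH2Cl2, 0 °C
Reagents that add atoms: tert-butyl hydroperoxide, CC(C)(C)OO
Why: Proposed new method: a cationic divalent-palladium quinoline-oxazoline tert-butylperoxide complex should bind the tertiary hydroxyl and one vinyl group of the prochiral carbinol in a five-membered chelate, so that the tert-butyl group of the ligand tells the two enantiotopic vinyl groups apart, after which syn-peroxypalladation puts oxygen on the internal carbon and a 1,2-hydride shift releases the methyl ketone, setting C10 by group selection while any ent-product is preferentially oxidised on to the achiral diketone and so raises the ee; the closest known reaction type is the Tsuji–Wacker oxidation of allylic alcohol derivatives to acyloins with the achiral quinoline-oxazoline palladium/TBHP catalyst.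

Step 2
Reactants: 2 (3R)-3-hydroxy-3-methylpent-4-en-2-one
Product: 3 (3R)-3-hydroxy-3-methyl-4-oxopentanal
Conditions: PdCl2(PhCN)2 (10 mol %), CuCl2·2H2O (10 mol %), AgNO2 (5 mol %), O2 (1 atm), tBuOH/MeNO2 15:1, 20 °C; crude aldehyde used at once
Reagents that add atoms: dioxygen, O=O
Why: Aldehyde-selective (anti-Markovnikov) Tsuji–Wacker oxidation with a nitrite co-catalyst, favoured here because the internal alkene carbon is neopentylic and flanked by the tertiary hydroxyl, and it touches no stereocentre.

Step 3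
Reactants: 4 (E)-cinnamaldehyde, 5 vinylmagnesium bromide
Product: 6 rac-(1E)-1-phenylpenta-1,4-dien-3-ol
Conditions: THF, −78 to 0 °C; aq. NH4Cl
Reagents that add atoms: none
Why: 1,2-Grignard addition to the enal gives the racemic bis-allylic alcohol.

Step 4
Reactants: 6 rac-(1E)-1-phenylpenta-1,4-dien-3-ol
Product: 7 (3S,1E)-1-phenylpenta-1,4-dien-3-ol
Conditions: immobilised Candida antarctica lipase B, vinyl acetate (3 equiv), MTBE, 30 °C, stopped at about 52 % conversion
Reagents that add atoms: none
Why: Lipase kinetic resolution by transesterification, in which Kazlauskas' rule (styryl large, vinyl medium) has the R alcohol acetylated and the S alcohol left behind, which fixes the later C6.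

Step 5
Reactants: 7 (3S,1E)-1-phenylpenta-1,4-dien-3-ol, 8 2-(bromomethyl)acrylic acid
Product: 9 (3S,1E)-1-phenylpenta-1,4-dien-3-yl 2-(bromomethyl)prop-2-enoate
Conditions: DCC, DMAP (5 mol %), CH2Cl2, 0 °C
Reagents that add atoms: none
Why: Steglich esterification makes the future lactone C–O bond at the acyl carbon only, so the carbinol configuration is retained.

Step 6
Reactants: 9 (3S,1E)-1-phenylpenta-1,4-dien-3-yl 2-(bromomethyl)prop-2-enoate
Product: 10 (5R)-3-(bromomethyl)-5-[(E)-2-phenylethenyl]furan-2(5H)-one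
Conditions: second-generation Grubbs catalyst, RuCl2(H2IMes)(PCy3)(=CHPh) (5 mol %), CH2Cl2 (0.01 M), 40 °C
Reagents that add atoms: none
Why: Ring-closing metathesis of the acrylate with the terminal vinyl group, which loads ruthenium much faster than the styryl group, gives the butenolide without touching the stereocentre, and the minor closure through the styryl group gives a constitutionally different 5-vinyl lactone that is removed by chromatography.

Step 7
Reactants: 10 (5R)-3-(bromomethyl)-5-[(E)-2-phenylethenyl]furan-2(5H)-one, 3 (3R)-3-hydroxy-3-methyl-4-oxopentanal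
Product: 12 (4R,5R)-4-[(1S,3R)-1,3-dihydroxy-3-methyl-4-oxopentyl]-3-methylidene-5-[(E)-2-phenylethenyl]oxolan-2-one, via allylzinc bromide 11 (not isolated)
Conditions: Zn dust (3 equiv), THF/sat. aq. NH4Cl 2:1, 0 °C to rt; 3 in slight excess
Reagents that add atoms: none
Why: Zinc Barbier allylation in which the allylzinc attacks the aldehyde (much faster than the ketone) through its γ-carbon C7 anti to the styryl group in a closed chair transition state, giving the 6,7-trans lactone and, because the ring fixes an E-type allylmetal, the 7,8-anti (8S) carbinol.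

Step 8
Reactants: 12 (4R,5R)-4-[(1S,3R)-1,3-dihydroxy-3-methyl-4-oxopentyl]-3-methylidene-5-[(E)-2-phenylethenyl]oxolan-2-one, 13 3-methylbutanoic acid
Product: 14 (1R,3R)-3-hydroxy-3-methyl-1-[(2R,3R)-4-methylidene-5-oxo-2-[(E)-2-phenylethenyl]oxolan-3-yl]-4-oxopentyl 3-methylbutanoate
Conditions: PPh3 (2 equiv), DIAD (2 equiv), 13 (3 equiv), toluene, 0 °C to rt
Reagents that add atoms: none
Why: Mitsunobu esterification installs the isovalerate by SN2 displacement with inversion at C8 (S to R), the tertiary C10 hydroxyl being too hindered to react.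

Step 9
Reactants: 14 (1R,3R)-3-hydroxy-3-methyl-1-[(2R,3R)-4-methylidene-5-oxo-2-[(E)-2-phenylethenyl]oxolan-3-yl]-4-oxopentyl 3-methylbutanoate, 15 methacrolein
Product: 17 (1R,3R,6R)-3,6-dihydroxy-3,7-dimethyl-1-[(2R,3R)-4-methylidene-5-oxo-2-[(E)-2-phenylethenyl]oxolan-3-yl]-4-oxooct-7-en-1-yl 3-methylbutanoate, via enol borinate 16 (not isolated)
Conditions: Ipc2BCl (1.3 equiv) of the handedness that delivers 17, Et3N (1.5 equiv), Et2O, −78 to 0 °C; then 15 (2 equiv), −78 to −20 °C; MeOH/pH 7 buffer work-up without peroxide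
Reagents that add atoms: none
Why: Paterson boron aldol in which the enol diisopinocampheylborinate of the methyl ketone (the only enolisable ketone position) adds to the re face of methacrolein under reagent control to give the 3R carbinol, while the esters and the lactone are not enolised by the chloroborane/amine pair.

Step 10
Reactants: 17 (1R,3R,6R)-3,6-dihydroxy-3,7-dimethyl-1-[(2R,3R)-4-methylidene-5-oxo-2-[(E)-2-phenylethenyl]oxolan-3-yl]-4-oxooct-7-en-1-yl 3-methylbutanoate
Product: 18 (3aR,4R,6R,9R,10Z,11aR)-6,9-dihydroxy-6,10-dimethyl-3-methylidene-2,7-dioxo-2,3,3a,4,5,6,7,8,9,11a-decahydrocyclodeca[b]furan-4-yl 3-methylbutanoate (target)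
Conditions: second-generation Hoveyda–Grubbs catalyst, RuCl2(H2IMes)(=CH-C6H4-2-OiPr) (20 mol % in portions), 1,4-benzoquinone (40 mol %), toluene (1 mM), 90 °C
Reagents that add atoms: none
Why: Ring-closing metathesis between the styryl and isopropenyl groups forms the trisubstituted C4=C5 bond, which the trans-lactone-fused ten-membered ring is expected to hold in the Z geometry, with styrene lost and benzoquinone suppressing ruthenium hydride isomerisation of the allylic alcohol.

## Compound list

1 | 3-methylpenta-1,4-dien-3-ol | C=CC(C)(O)C=C | starting material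
2 | (3R)-3-hydroxy-3-methylpent-4-en-2-one | CC(=O)[C@](C)(O)C=C | intermediate
3 | (3R)-3-hydroxy-3-methyl-4-oxopentanal | CC(=O)[C@](C)(O)CC=O | intermediate
4 | (E)-cinnamaldehyde | O=C/C=C/c1ccccc1 | starting material
5 | vinylmagnesium bromide | C=C[Mg]Br | starting material
6 | rac-(1E)-1-phenylpenta-1,4-dien-3-ol | C=CC(O)/C=C/c1ccccc1 | intermediate
7 | (3S,1E)-1-phenylpenta-1,4-dien-3-ol | C=C[C@H](O)/C=C/c1ccccc1 | intermediate
8 | 2-(bromomethyl)acrylic acid | C=C(CBr)C(=O)O | starting material
9 | (3S,1E)-1-phenylpenta-1,4-dien-3-yl 2-(bromomethyl)prop-2-enoate | C=C[C@H](OC(=O)C(=C)CBr)/C=C/c1ccccc1 | intermediate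
10 | (5R)-3-(bromomethyl)-5-[(E)-2-phenylethenyl]furan-2(5H)-one | BrCC1=C[C@@H](/C=C/c2ccccc2)OC1=O | intermediate
11 | {[(5R)-2-oxo-5-[(E)-2-phenylethenyl]-2,5-dihydrofuran-3-yl]methyl}zinc bromide | Br[Zn]CC1=C[C@@H](/C=C/c2ccccc2)OC1=O | intermediate
12 | (4R,5R)-4-[(1S,3R)-1,3-dihydroxy-3-methyl-4-oxopentyl]-3-methylidene-5-[(E)-2-phenylethenyl]oxolan-2-one | C=C1C(=O)O[C@H](/C=C/c2ccccc2)[C@H]1[C@@H](O)C[C@@](C)(O)C(C)=O | intermediate
13 | 3-methylbutanoic acid (isovaleric acid) | CC(C)CC(=O)O | starting material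
14 | (1R,3R)-3-hydroxy-3-methyl-1-[(2R,3R)-4-methylidene-5-oxo-2-[(E)-2-phenylethenyl]oxolan-3-yl]-4-oxopentyl 3-methylbutanoate | C=C1C(=O)O[C@H](/C=C/c2ccccc2)[C@H]1[C@H](OC(=O)CC(C)C)C[C@@](C)(O)C(C)=O | intermediate
15 | methacrolein | C=C(C)C=O | starting material
16 | enol bis(isopinocampheyl)borinate of 14 (boron on the C1 enol oxygen, C10 hydroxyl free; hand of the Ipc groups not drawn) | C=C1C(=O)O[C@H](/C=C/c2ccccc2)[C@H]1[C@H](OC(=O)CC(C)C)C[C@@](C)(O)C(=C)OB(C1CC2CC(C1C)C2(C)C)C1CC2CC(C1C)C2(C)C | intermediate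
17 | (1R,3R,6R)-3,6-dihydroxy-3,7-dimethyl-1-[(2R,3R)-4-methylidene-5-oxo-2-[(E)-2-phenylethenyl]oxolan-3-yl]-4-oxooct-7-en-1-yl 3-methylbutanoate | C=C1C(=O)O[C@H](/C=C/c2ccccc2)[C@H]1[C@H](OC(=O)CC(C)C)C[C@@](C)(O)C(=O)C[C@@H](O)C(C)=C | intermediate
18 | (3aR,4R,6R,9R,10Z,11aR)-6,9-dihydroxy-6,10-dimethyl-3-methylidene-2,7-dioxo-2,3,3a,4,5,6,7,8,9,11a-decahydrocyclodeca[b]furan-4-yl 3-methylbutanoate | C=C1C(=O)O[C@@H]2/C=C(/C)[C@H](O)CC(=O)[C@](C)(O)C[C@@H](OC(=O)CC(C)C)[C@@H]12 | target

## Step count and risks

Total step count: 10. Longest linear sequence: 8 (steps 3 to 10); the keto-aldehyde branch is 2 steps (steps 1 and 2).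

Three steps most likely to fail:

**Step 1 (the proposed new desymmetrising Wacker oxidation).** It may give low ee, or the cationic palladium may rearrange the tertiary bis-allylic alcohol. The fallback uses known chemistry only; it sets out from 1 and comes back at 12. Compound 1 is oxidised with the established achiral quinoline-oxazoline palladium/TBHP Wacker catalyst to racemic 3-hydroxy-3-methylpent-4-en-2-one F1. The step 2 conditions turn this into racemic 3-hydroxy-3-methyl-4-oxopentanal F2. Barbier coupling of F2 with enantiopure 10 as in step 7 then uses the bromolactone as the resolving partner. It gives 12 together with its C10 epimer (4R,5R)-4-[(1S,3S)-1,3-dihydroxy-3-methyl-4-oxopentyl]-3-methylidene-5-[(E)-2-phenylethenyl]oxolan-2-one F3, which is removed by chromatography. This replaces the catalytic desymmetrisation by a resolution through diastereomers and costs half of the keto-aldehyde.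

**Step 8 (Mitsunobu inversion with an aliphatic acid).** The secondary alcohol is hindered and homoallylic, so elimination towards C7 is possible, and the γ-hydroxy ketone can sit partly as a cyclic hemiketal. The fallback sets C8 correctly when the C7–C8 bond is made instead of inverting it; it sets out from 10 (with 3) and comes back at 14. Compound 10 is converted with hexabutylditin and catalytic Pd(PPh3)4 into (5R)-5-[(E)-2-phenylethenyl]-3-[(tributylstannyl)methyl]furan-2(5H)-one F4. BF3·OEt2-promoted addition of F4 to 3 at −78 °C runs through an open antiperiplanar transition state, which gives the 7,8-syn adduct, still anti to the styryl group. The product is (4R,5R)-4-[(1R,3R)-1,3-dihydroxy-3-methyl-4-oxopentyl]-3-methylidene-5-[(E)-2-phenylethenyl]oxolan-2-one F5. Acylation of its secondary hydroxyl with isovaleric anhydride and DMAP, with retention, gives 14.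

**Step 10 (macrocyclic ring-closing metathesis).** Closure to a strained trisubstituted cyclodecene may stall, oligomerise or give the E isomer. The fallback closes the ring at C2–C3 by an aldol reaction instead; it sets out from 14 and ends at 18.
- Ozonolysis of the styryl group of 14 (O3, CH2Cl2/MeOH, −78 °C, then Me2S; the electron-poor methylidene lactone is spared) gives (1R,3R)-1-[(2S,3R)-2-formyl-4-methylidene-5-oxooxolan-3-yl]-3-hydroxy-3-methyl-4-oxopentyl 3-methylbutanoate F6.
- Stork–Zhao-type Wittig olefination with the ylide from (1-iodoethyl)triphenylphosphonium iodide and NaHMDS gives the Z vinyl iodide (1R,3R)-3-hydroxy-1-[(2S,3R)-2-[(Z)-2-iodoprop-1-en-1-yl]-4-methylidene-5-oxooxolan-3-yl]-3-methyl-4-oxopentyl 3-methylbutanoate F7.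
- Formylation with Pd(PPh3)4, CO and Bu3SnH, with retention of geometry, gives the Z enal (1R,3R)-3-hydroxy-3-methyl-1-[(2R,3R)-4-methylidene-2-[(Z)-2-methyl-3-oxoprop-1-en-1-yl]-5-oxooxolan-3-yl]-4-oxopentyl 3-methylbutanoate F8.
- Intramolecular boron aldol of the methyl ketone of F8 onto its enal (Cy2BCl, Et3N, high dilution) closes the ten-membered ring to 18. The C3 configuration is then set by the ring and has to be checked.

## Further compounds

F1 | step 1 | rac-3-hydroxy-3-methylpent-4-en-2-one | CC(=O)C(C)(O)C=C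
F2 | step 1 | rac-3-hydroxy-3-methyl-4-oxopentanal | CC(=O)C(C)(O)CC=O
F3 | step 1 | (4R,5R)-4-[(1S,3S)-1,3-dihydroxy-3-methyl-4-oxopentyl]-3-methylidene-5-[(E)-2-phenylethenyl]oxolan-2-one | C=C1C(=O)O[C@H](/C=C/c2ccccc2)[C@H]1[C@@H](O)C[C@](C)(O)C(C)=O
F4 | step 8 | (5R)-5-[(E)-2-phenylethenyl]-3-[(tributylstannyl)methyl]furan-2(5H)-one | CCCC[Sn](CCCC)(CCCC)CC1=C[C@@H](/C=C/c2ccccc2)OC1=O
F5 | step 8 | (4R,5R)-4-[(1R,3R)-1,3-dihydroxy-3-methyl-4-oxopentyl]-3-methylidene-5-[(E)-2-phenylethenyl]oxolan-2-one | C=C1C(=O)O[C@H](/C=C/c2ccccc2)[C@H]1[C@H](O)C[C@@](C)(O)C(C)=O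
F6 | step 10 | (1R,3R)-1-[(2S,3R)-2-formyl-4-methylidene-5-oxooxolan-3-yl]-3-hydroxy-3-methyl-4-oxopentyl 3-methylbutanoate | C=C1C(=O)O[C@H](C=O)[C@H]1[C@H](OC(=O)CC(C)C)C[C@@](C)(O)C(C)=O
F7 | step 10 | (1R,3R)-3-hydroxy-1-[(2S,3R)-2-[(Z)-2-iodoprop-1-en-1-yl]-4-methylidene-5-oxooxolan-3-yl]-3-methyl-4-oxopentyl 3-methylbutanoate | C=C1C(=O)O[C@H](/C=C(/C)I)[C@H]1[C@H](OC(=O)CC(C)C)C[C@@](C)(O)C(C)=O
F8 | step 10 | (1R,3R)-3-hydroxy-3-methyl-1-[(2R,3R)-4-methylidene-2-[(Z)-2-methyl-3-oxoprop-1-en-1-yl]-5-oxooxolan-3-yl]-4-oxopentyl 3-methylbutanoate | C=C1C(=O)O[C@H](/C=C(/C)C=O)[C@H]1[C@H](OC(=O)CC(C)C)C[C@@](C)(O)C(C)=O
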